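(The numbers of this flask belong to no real substance; the result is computed.)

The coupling partner is the limiting reagent: its charge of 0.800 equiv is smaller than the second substrate's 1.00 equiv, and the starting material and second substrate compete for it.

- alpha: starting material 0.20 M; coupling partner 0.800 equiv; second substrate 1.00 equiv; temperature 100 °C; time 2.0 h
- delta: starting material 0.20 M; coupling partner 0.800 equiv; second substrate 1.00 equiv; temperature 70 °C; time 2.0 h

- the flask with the highest amount of target, in percent of the starting material charged ("all alike" if they lie within 1.5 percentage points) (alpha / delta / all alike)
- final target, as a percentage of the starting material charged, in alpha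
- final target, as a percentage of the starting material charged, in delta

    starting material + coupling partner ⇌ target (K1 = 11 L mol⁻¹, k1 = 0.0016 L mol⁻¹ s⁻¹, Ea1 = 80.0 kJ mol⁻¹, ΔH1 = −28.0 kJ mol⁻¹)
    second substrate + coupling partner → second product (k2 = 0.0019 L mol⁻¹ s⁻¹, Ea2 = 61.0 kJ mol⁻¹)
    coupling partner ⇌ dormant form (K3 = 3.0, k3 = 1.4 × 10⁻⁴ s⁻¹, Ea3 = 130 kJ mol⁻¹, ΔH3 = −84.0 kJ mol⁻¹)
    coupling partner → decomposed reagent (k4 = 3.1 × 10⁻⁴ s⁻¹, Ea4 = 126 kJ mol⁻¹)
    (constants at 100 °C)

- all constants are for 100 °C and move with temperature by the activation energies and enthalpies

A balance of the coupling partner, with the other two charges held at their starting values, makes each loss pseudo-first-order. The constant L is the sum of these losses, and spent partner times the target's part of L gives the target. In alpha, L is 4.14 h⁻¹, and the target's part is 27.8 %. In delta, the target step contributes 0.121 h⁻¹, the second substrate 0.245 h⁻¹, and dormancy with decomposition 0.0450 h⁻¹, so L is 0.411 h⁻¹. The target share φ, the target step's part of the partner's total loss, is then 29.4 % in delta.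

Temperature is the first setting: cooling from alpha to delta leaves φ close to where it was but makes L smaller. Time comes next. By this balance the partner's half-life in alpha is 10.0 min, shorter than the 2.0 h run, so by hand alpha's target is φ times the charge, decayed by its own back step, whose half-life is 1.32 h. That gives 7.81 %. In delta the back step's half-life is 27.8 h, longer than the run, so it drops out. The spent fraction is 56.0 %, and the hand figure is 13.2 %. The partner's charge enters this rule in proportion. Raising the starting concentration with the equivalents held raises both bimolecular terms together, so L grows while their ratio stays.

This reckoning puts delta ahead, but the forecast differs: it calls the flasks all alike, with 11.1 % (10.2 % to 12 %) in alpha, where “target then leaks back”, and 12.2 % (11.5 % to 12.9 %) in delta.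

The simulation gives 11.4 % in alpha and 12.3 % in delta, so the flasks count as all alike. Alpha stands above its hand figure and delta below its own. Delta keeps 48 % of its partner free, and φ, reckoned at the starting concentrations, times the rest of the charge gives 12.2 %. For delta, settings moved one at a time by the same factor rank: coupling partner (3.5 points), then starting material (2.3 points), then time (2 points), then second substrate (0.66 points). Neither flask has come to rest: after 20.0 h, alpha's target falls to 0.330 %, while delta's climbs to 18.6 %.

The same flask as delta run at 55 °C has L of 0.132 h⁻¹ and φ of 25.5 %, which gives 4.73 % of target by hand. The computed flask gives 4.61 %.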